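## The problem

Target 18 joins a 4-hydroxy-3,5-dimethoxyphenyl ring (ring A) to a methoxylated arene bearing an (E)-3-hydroxypropenyl chain (ring B) through a 1,4-dioxane fused to ring B. In that dioxane C7 carries ring A and is bonded to O1, while C8 carries the hydroxymethyl carbon C9 and is bonded to O4, the ring B oxygen that sits between the methoxy-bearing carbon and the O1-bearing carbon. The first task is regiochemical: two neighbouring ring B oxygens that differ only in their surroundings must be told apart, C8 going to the flanked O4 and C7 to O1. The second is stereochemical: C7 and C8 are both S and trans. C7 is benzylic and para to a free phenol, so its bond to O1 can open and close through a quinone methide; C7 can therefore be left to thermodynamic control by C8 (trans, both substituents equatorial), whereas C8 cannot be epimerised and must be secured in the absolute sense on its own. Three groups restrict the reagents: the free 2,6-dimethoxyphenol (easily oxidised to phenoxyl radicals and quinone methides), the para-hydroxybenzyl aryl ether at C7 (labile to strong acid), and the E-cinnamyl alcohol (acid-sensitive, oxidisable, and a triplet-energy acceptor that isomerises under light). The feature that invites the key step is the chain C7–C8–C9–O: closed on itself it is an oxetane, the formal adduct of the ring A aldehyde (C7=O) and a vinyl ether on O4 (C8=C9). The aldehyde oxygen then ends as the C9 hydroxyl, and the ring strain later pays for handing C7 over to O1.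

## Retrosynthesis

**Side chain (18 ⇒ 17 ⇒ 15 + 16).** The allylic alcohol of 18 is traced to cinnamate 17, and the C=C bond of 17 is cut to aldehyde 15 and the stabilised ylide 16. This cut comes first because a styrene-type alkene would accept triplet energy and isomerise in the photochemical step. Cutting at the aryl–vinyl bond instead would put a halide on ring B and remove the para acceptor on which the ring B regiochemistry rests. Aldehyde 15 lacks two of the side-chain carbons and has no E/Z element. The forward steps must tolerate a free phenol and a primary alcohol and give the E isomer; a neutral Wittig reaction and a cold i-Bu2AlH reduction do.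

**Formyl group (15 ⇒ 13).** The aldehyde is traced to the nitrile of 13, with no skeletal change. A nitrile is preferred to an ester because it is reduced directly to the aldehyde level. An ester would pass through the benzylic alcohol and an oxidation that the free 2,6-dimethoxyphenol is unlikely to survive. The nitrile is transparent at the irradiation wavelength, inert to carbonate in methanol and to lipase, and as a para acceptor it makes the O4 phenol the more acidic of the two ring B phenols. The forward reduction also removes the acetate of 13.

**Absolute configuration (13 ⇒ 12).** Acetate 13 is cut at its acyl–O9 bond to racemic alcohol 12; a lipase selects the enantiomer. No catalyst is established that transmits asymmetry in an intermolecular aldehyde–enol ether photocycloaddition between partners that offer it no binding site, so the plan does not rest on one. The resolution is placed at 12 because this is the first compound with a handle (the C9 hydroxyl) next to C8, and C7 has already converged there. The price is half of the material at this point. The forward step must discriminate a stereocentre one carbon from the reacting hydroxyl, a task this lipase class performs on hydroxymethyl-benzodioxanes.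

**Dioxane ring (12 ⇒ 9).** The C7–O1 bond is cut and the C7–O(C9) bond restored, which turns the dioxane into the 2-aryl-3-aryloxyoxetane 9, in which C7 may have either configuration. Against an oxidative generation of the same quinone methide, this isomerisation needs no oxidant near two electron-rich phenols. The precursor carries both phenols masked and no free hydroxyl. Forward, removal of the two masks must lead through bisphenol 10 to quinone methide 11; O1 must then add 6-exo and reversibly, so that both C7 epimers of 9 give the trans ring.

**Oxetane (9 ⇒ 6 + 8).** The C7–C8 and O–C9 bonds are cut together, a retro-[2+2] that gives aldehyde 8 and aryl vinyl ether 6. Cuts at C7–O1 alone leave a three-carbon chain with two stereocentres to be built beforehand; this cut leaves two flat, achiral arenes. The forward photocycloaddition must be regioselective (aryloxy at C3 of the oxetane) and must spare every other group. It need control neither stereocentre, since C7 converges later and C8 is resolved.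

**Fragments (6 ⇒ 4 + 5; 4 ⇒ 3 ⇒ 1; 8 ⇒ 7).** The vinyl–O4 bond of 6 is cut to phenol 4 and the vinylboron reagent 5. The O3–Si bond of 4 is cut to catechol 3, and the nitrile of 3 is traced to commercial aldehyde 1. The forward silylation must choose the less hindered, less acidic 3-hydroxyl, which the para nitrile and the methoxy neighbour of the 4-hydroxyl both favour. Pivalate 8 comes from syringaldehyde 7 in one acylation.

## Roads not taken

**Alternative 1:** Oxidative closure through a quinone methide. The cut is again C7–O1, but the precursor A1 is an open-chain ether in which C7 is a methylene and C8 already carries O4. DDQ or Ag2O removes the phenolic and the benzylic hydrogen of ring A, and the ring B phenol O1 adds to C7 to give cinnamate A2.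
- Merits: C8 can come from an enantiopure building block, so no material is lost in a resolution, and the closure is the same reversible, trans-selective addition used here. In absolute stereocontrol this road is better than the chosen one.
- Weak points: the oxidant must single out ring A in the presence of a second oxidisable phenol on ring B and a conjugated ester. A1 also needs a secondary alkyl aryl ether at an oxygen flanked on both sides, plus two differentiated phenols, which lengthens the assembly.
- Comparison: the chosen plan sets against it a redox-neutral route to the quinone methide and a two-component assembly from achiral arenes.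

**Alternative 2:** Ring expansion of a catechol benzylidene acetal. The cut is C7–C8 plus O4–C8: C8 is inserted between C7 and O4 of the five-membered acetal A3. A confined chiral Brønsted acid of the imidodiphosphorimidate class would ionise the C7–O4 bond, ethyl diazoacetate A4 would add through carbon, and O4 would displace N2 to give diester A5.
- Merits: short, convergent, and catalytic in chirality if it worked; it would then beat the chosen plan in enantiocontrol.
- Weak points: it rests on two unproven selectivities. Nothing strongly distinguishes the two acetal C–O bonds, and ionising the other one gives the regioisomeric dioxane. The diazonium intermediate usually undergoes 1,2-shift faster than capture by a weakly nucleophilic phenol. C8 in A5 is also α to an ester and epimerisable, and the two esters must be told apart afterwards.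
- Comparison: the chosen plan asks nothing unproven of any step and pays with a resolution.

**Alternative 3:** Copper-catalysed aryl ether closure. The cut is the aryl–O1 bond. Bromo alcohol A6, with both stereocentres in place, is closed with CuI, 3,4,7,8-tetramethyl-1,10-phenanthroline and Cs2CO3 to the fully protected target A7, with retention at C7 and C8.
- Merits: both centres are set by established acyclic methods and are not touched in the ring closure. Stereochemically this is the most reliable of the four roads, and better than the chosen one on that count.
- Weak points: A6 needs the hindered O4–C8 ether made with defined configuration next to a benzylic carbinol. A benzylic alkoxide β to an aryloxy group is heated with carbonate. Three protecting groups must be removed at the end, the allyl ether with zerovalent palladium beside a cinnamyl system.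
- Comparison: the step count is roughly double; the chosen plan sets brevity and the absence of end-game deprotections against the stereochemical security of this road.

Key step: step 5

Remark: compounds 9 to 12 are racemates; their names carry rac and their SMILES show the enantiomer with C8 as in 18; compound 9 is in addition a mixture of cis and trans isomers, so C7 is left open in its SMILES; from 13 on every compound is a single enantiomer.
Remark: the lipase is taken to acylate the (2S,3S) alcohol faster, the sense suggested by analogy with flavonolignan benzodioxanes; should it prefer the (2R,3R) alcohol, the unreacted (2S,3S) alcohol enters step 8 in place of 13 with no other change.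

Step 1
Reactants: 1 3,4-dihydroxy-5-methoxybenzaldehyde (5-hydroxyvanillin)
Product: 3 3,4-dihydroxy-5-methoxybenzonitrile, via aldoxime 2 (not isolated)
Conditions: NH2OH·HCl, HCO2Na, HCO2H, 100 °C
Reagents that add atoms: hydroxylamine hydrochloride, NO.Cl
Why: One-pot oxime formation and formic acid-mediated dehydration (aldehyde-to-nitrile conversion); the medium is non-oxidising, so the catechol survives, and any aryl formate is lost on aqueous work-up.

Step 2
Reactants: 3 3,4-dihydroxy-5-methoxybenzonitrile
Product: 4 3-(tert-butyldimethylsilyloxy)-4-hydroxy-5-methoxybenzonitrile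
Conditions: tert-butyldimethylsilyl chloride (1.05 equiv), imidazole, DMF, 0 °C to rt
Reagents that add atoms: tert-butyldimethylsilyl chloride, C[Si](C)(Cl)C(C)(C)C
Why: Regioselective phenol silylation: the 3-hydroxyl has one ortho neighbour and the 4-hydroxyl two, and silyl groups migrate between catechol oxygens under basic conditions towards the isomer that leaves the more acidic phenol (para to the nitrile) free, so kinetic and thermodynamic preferences point the same way.

Step 3
Reactants: 4 3-(tert-butyldimethylsilyloxy)-4-hydroxy-5-methoxybenzonitrile; 5 2,4,6-trivinylcyclotriboroxane–pyridine complex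
Product: 6 3-(tert-butyldimethylsilyloxy)-5-methoxy-4-(vinyloxy)benzonitrile
Conditions: Cu(OAc)2, pyridine, CH2Cl2, air, rt
Reagents that add atoms: none
Why: Copper-promoted oxidative O-vinylation of a phenol with a vinylboron reagent (Chan–Lam-type coupling); room temperature and a weak base spare the silyl ether and the nitrile and leave little opportunity for silyl migration, and the small vinyl group can be delivered to a phenol with two ortho substituents.

Step 4
Reactants: 7 4-hydroxy-3,5-dimethoxybenzaldehyde (syringaldehyde)
Product: 8 4-formyl-2,6-dimethoxyphenyl 2,2-dimethylpropanoate (pivalate)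
Conditions: pivaloyl chloride, Et3N, 4-(dimethylamino)pyridine (cat.), CH2Cl2, 0 °C to rt
Reagents that add atoms: pivaloyl chloride, CC(C)(C)C(=O)Cl
Why: Nucleophile-catalysed acylation of a hindered phenol; the pivalate removes the phenolic hydrogen donor, lowers the donor strength of the para oxygen towards the carbonyl chromophore and is the slower of the two masks to leave in step 6.

Step 5
Reactants: 6 3-(tert-butyldimethylsilyloxy)-5-methoxy-4-(vinyloxy)benzonitrile; 8 4-formyl-2,6-dimethoxyphenyl pivalate
Product: 9 rac-4-{(3S)-3-[2-(tert-butyldimethylsilyloxy)-4-cyano-6-methoxyphenoxy]oxetan-2-yl}-2,6-dimethoxyphenyl pivalate (cis/trans mixture at C7)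
Conditions: hν (365 nm, borosilicate), benzene, degassed, 15 °C; 6 (2 equiv), excess recovered
Reagents that add atoms: none
Why: Paternò–Büchi reaction: only aldehyde 8 absorbs at 365 nm, and its triplet adds through oxygen to the unsubstituted terminus C9 of vinyl ether 6, giving a 1,4-biradical with one radical at C8 (stabilised by O4) and one at benzylic C7. After intersystem crossing, C7–C8 recombination closes the oxetane, so the four-membered ring is formed stepwise, O–C9 first and C7–C8 second, in a formal [2+2] cycloaddition. The closest known reaction type is the photocycloaddition of aromatic aldehydes to enol ethers and silyl enol ethers, which gives 3-alkoxyoxetanes with this orientation. The selectivity the step needs is regiochemical (aryloxy on C3, not the 2-aryloxy acetal), and the greater stability of the α-aryloxy radical secures it. No stereocontrol is asked of the step and no element in either partner provides any: C8 is formed as the racemate and resolved in step 7, and C7 is formed in both configurations, so that 9 is a cis/trans mixture that is carried on unseparated and converges in step 6. Chemoselectivity rests on the masks: the silyl ether hides a phenol that would quench the triplet by hydrogen transfer, and neither nitrile, pivalate nor silyl group absorbs at this wavelength or offers an easily abstracted hydrogen.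

Step 6
Reactants: 9 rac-oxetane pivalate (cis/trans mixture at C7 from step 5)
Product: 12 rac-(2S,3S)-3-(4-hydroxy-3,5-dimethoxyphenyl)-2-(hydroxymethyl)-8-methoxy-2,3-dihydro-1,4-benzodioxine-6-carbonitrile (trans), via bisphenol oxetane 10 (not isolated), via quinone methide 11 (not isolated)
Conditions: K2CO3, MeOH, rt, then 50 °C
Reagents that add atoms: none
Why: Methanolysis frees O1 (aryl silyl ether, fast) and then the hindered ring A pivalate; the ring A phenoxide of 10 expels the C9 alkoxide from benzylic C7 (1,6-elimination of a para-hydroxybenzyl ether, driven by oxetane strain) to give 11, and the ring B phenoxide O1 adds to C7 in a 6-exo-trig 1,6-addition. Because this addition is reversible for a para-hydroxybenzyl aryl ether in base, both C7 epimers of 9 converge on the trans ring, while C8 is not touched.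

Step 7
Reactants: 12 rac-trans-benzodioxane nitrile
Product: 13 [(2S,3S)-6-cyano-3-(4-hydroxy-3,5-dimethoxyphenyl)-8-methoxy-2,3-dihydro-1,4-benzodioxin-2-yl]methyl acetate
Conditions: immobilised Candida antarctica lipase B, vinyl acetate, t-BuOMe/THF, 35 °C, stopped near 45% conversion
Reagents that add atoms: vinyl acetate, CC(=O)OC=C
Why: Lipase-catalysed kinetic resolution by irreversible acetylation of the primary alcohol next to C8, a reaction type established for hydroxymethyl-1,4-benzodioxanes; the (2S,3S) alcohol is expected to react faster and 13 is separated from the slower (2R,3R) alcohol by chromatography, the phenol not being acylated by the enzyme. No stereocentre is made; the absolute configuration of the route is selected here.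

Step 8
Reactants: 13 (2S,3S)-acetate
Product: 15 (2S,3S)-3-(4-hydroxy-3,5-dimethoxyphenyl)-2-(hydroxymethyl)-8-methoxy-2,3-dihydro-1,4-benzodioxine-6-carbaldehyde, via aldimine 14 (not isolated)
Conditions: i-Bu2AlH (excess), CH2Cl2, −78 to 0 °C; then aq. KNaC4H4O6, cold 1 M HCl
Reagents that add atoms: water, O
Why: Partial reduction of an aromatic nitrile by i-Bu2AlH stops at the N-aluminated aldimine 14, which is hydrolysed on work-up; the same reagent cleaves the acetate reductively, excess hydride covers the phenol, and no oxidant ever meets the free 2,6-dimethoxyphenol.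

Step 9
Reactants: 15 (2S,3S)-aldehyde; 16 methyl (triphenylphosphoranylidene)acetate
Product: 17 methyl (2E)-3-[(2S,3S)-3-(4-hydroxy-3,5-dimethoxyphenyl)-2-(hydroxymethyl)-8-methoxy-2,3-dihydro-1,4-benzodioxin-6-yl]prop-2-enoate
Conditions: CH2Cl2, rt
Reagents that add atoms: none
Why: Wittig olefination with a stabilised ylide: neutral conditions tolerate the free phenol and alcohol, and reversible oxaphosphetane formation gives the E-alkene with aromatic aldehydes.

Step 10
Reactants: 17 (2S,3S)-cinnamate
Product: 18 4-[(2S,3S)-3-(hydroxymethyl)-7-[(1E)-3-hydroxyprop-1-en-1-yl]-5-methoxy-2,3-dihydro-1,4-benzodioxin-2-yl]-2,6-dimethoxyphenol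
Conditions: i-Bu2AlH (excess), CH2Cl2/THF, −78 to −20 °C; then aq. KNaC4H4O6
Reagents that add atoms: none
Why: 1,2-Reduction of an α,β-unsaturated ester by i-Bu2AlH at low temperature gives the allylic alcohol without touching the alkene geometry or the two stereocentres; phenol and primary alcohol are carried as aluminium alkoxides and a neutral work-up protects the cinnamyl alcohol.

## Compound list

1 | 3,4-dihydroxy-5-methoxybenzaldehyde (5-hydroxyvanillin) | COc1cc(C=O)cc(O)c1O | starting material
2 | (E)-3,4-dihydroxy-5-methoxybenzaldehyde oxime | COc1cc(/C=N/O)cc(O)c1O | intermediate (not isolated)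
3 | 3,4-dihydroxy-5-methoxybenzonitrile | COc1cc(C#N)cc(O)c1O | intermediate
4 | 3-(tert-butyldimethylsilyloxy)-4-hydroxy-5-methoxybenzonitrile | COc1cc(C#N)cc(O[Si](C)(C)C(C)(C)C)c1O | intermediate
5 | 2,4,6-trivinylcyclotriboroxane–pyridine complex | C=CB1OB(C=C)OB(C=C)O1.c1ccncc1 | starting material
6 | 3-(tert-butyldimethylsilyloxy)-5-methoxy-4-(vinyloxy)benzonitrile | COc1cc(C#N)cc(O[Si](C)(C)C(C)(C)C)c1OC=C | intermediate
7 | 4-hydroxy-3,5-dimethoxybenzaldehyde (syringaldehyde) | COc1cc(C=O)cc(OC)c1O | starting material
8 | 4-formyl-2,6-dimethoxyphenyl pivalate | COc1cc(C=O)cc(OC)c1OC(=O)C(C)(C)C | intermediate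
9 | rac-4-{(3S)-3-[2-(tert-butyldimethylsilyloxy)-4-cyano-6-methoxyphenoxy]oxetan-2-yl}-2,6-dimethoxyphenyl pivalate (cis and trans isomers together, i.e. both C7 epimers; C8 shown as in 18) | N#Cc1cc(OC)c(O[C@H]2COC2c3cc(OC)c(OC(=O)C(C)(C)C)c(OC)c3)c(O[Si](C)(C)C(C)(C)C)c1 | intermediate
10 | rac-3-hydroxy-4-{[(3S)-2-(4-hydroxy-3,5-dimethoxyphenyl)oxetan-3-yl]oxy}-5-methoxybenzonitrile (both C7 epimers) | N#Cc1cc(OC)c(O[C@H]2COC2c3cc(OC)c(O)c(OC)c3)c(O)c1 | intermediate (not isolated)
11 | rac-4-{[(2R)-1-(3,5-dimethoxy-4-oxocyclohexa-2,5-dien-1-ylidene)-3-hydroxypropan-2-yl]oxy}-3-hydroxy-5-methoxybenzonitrile (quinone methide; C8 spatially as in 18, the descriptor changes because C7 is trigonal) | N#Cc1cc(OC)c(O[C@@H](CO)C=C2C=C(OC)C(=O)C(OC)=C2)c(O)c1 | intermediate (not isolated)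
12 | rac-(2S,3S)-3-(4-hydroxy-3,5-dimethoxyphenyl)-2-(hydroxymethyl)-8-methoxy-2,3-dihydro-1,4-benzodioxine-6-carbonitrile (trans) | COc1cc([C@@H]2Oc3cc(C#N)cc(OC)c3O[C@H]2CO)cc(OC)c1O | intermediate
13 | [(2S,3S)-6-cyano-3-(4-hydroxy-3,5-dimethoxyphenyl)-8-methoxy-2,3-dihydro-1,4-benzodioxin-2-yl]methyl acetate | COc1cc([C@@H]2Oc3cc(C#N)cc(OC)c3O[C@H]2COC(C)=O)cc(OC)c1O | intermediate
14 | 4-[(2S,3S)-3-(hydroxymethyl)-7-(iminomethyl)-5-methoxy-2,3-dihydro-1,4-benzodioxin-2-yl]-2,6-dimethoxyphenol (aldimine, present as its N-aluminium derivative) | COc1cc([C@@H]2Oc3cc(C=N)cc(OC)c3O[C@H]2CO)cc(OC)c1O | intermediate (not isolated)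
15 | (2S,3S)-3-(4-hydroxy-3,5-dimethoxyphenyl)-2-(hydroxymethyl)-8-methoxy-2,3-dihydro-1,4-benzodioxine-6-carbaldehyde | COc1cc([C@@H]2Oc3cc(C=O)cc(OC)c3O[C@H]2CO)cc(OC)c1O | intermediate
16 | methyl (triphenylphosphoranylidene)acetate | COC(=O)C=P(c1ccccc1)(c1ccccc1)c1ccccc1 | starting material
17 | methyl (2E)-3-[(2S,3S)-3-(4-hydroxy-3,5-dimethoxyphenyl)-2-(hydroxymethyl)-8-methoxy-2,3-dihydro-1,4-benzodioxin-6-yl]prop-2-enoate | COc1cc([C@@H]2Oc3cc(/C=C/C(=O)OC)cc(OC)c3O[C@H]2CO)cc(OC)c1O | intermediate
18 | 4-[(2S,3S)-3-(hydroxymethyl)-7-[(1E)-3-hydroxyprop-1-en-1-yl]-5-methoxy-2,3-dihydro-1,4-benzodioxin-2-yl]-2,6-dimethoxyphenol | COc1cc([C@@H]2Oc3cc(/C=C/CO)cc(OC)c3O[C@H]2CO)cc(OC)c1O | target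

## Step count and least certain steps

Total step count: 10. Longest linear sequence: 9 steps (steps 1, 2, 3, 5, 6, 7, 8, 9, 10); step 4 is the side branch.

**Step 5 (key step).** Most likely failure: inefficient cycloaddition. The triplet of an oxygen-rich benzaldehyde has partial π,π* character and may decay or be photoreduced faster than it adds to a moderately electron-rich aryl vinyl ether; some addition with the opposite orientation is also possible. Fallback: the C7–C8 bond is made by aldol chemistry instead, setting out from 4 and 8 and returning at 12. Phenol 4 is alkylated with ethyl bromoacetate (K2CO3, acetone) to ethyl 2-[2-(tert-butyldimethylsilyloxy)-4-cyano-6-methoxyphenoxy]acetate F1. Its lithium enolate (LiN(i-Pr)2, THF, −78 °C) adds to aldehyde 8 to give the β-hydroxy ester F2. NaBH4 reduces the ester to the 1,3-diol F3, and K2CO3 in MeOH removes silyl and pivaloyl groups to give the bisphenol triol F4. Catalytic p-toluenesulfonic acid ionises the benzylic alcohol of F4, and O1 closes to 12 under thermodynamic control.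

**Step 6.** Most likely failure: sluggish or misdirected opening. The phenoxide may not expel an alkoxide from the oxetane at 50 °C, methanol may add to C7 of 11 in competition with O1, or 11 may lose the C8 proton to give an enol ether. Fallback: a cationic instead of an anionic opening, setting out from 9 and returning at 12. Bu4NF buffered with AcOH removes only the silyl group to give the phenol oxetane pivalate F5. BF3·OEt2 in CH2Cl2 at low temperature opens the oxetane at benzylic C7, and the free O1 phenol captures the cation to give the pivalate-protected benzodioxane F6 as C7 epimers. K2CO3 in MeOH then removes the pivalate and equilibrates C7 to give 12.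

**Step 7.** Most likely failure: insufficient discrimination of the enantiomers, since the stereocentre is one carbon away from the reacting hydroxyl; a preference opposite to the assumed one is covered by the remark before the steps. Fallback: classical resolution through covalent diastereomers, setting out from 12 and returning at 15. Acylation of 12 with (1S,4R)-camphanic chloride (Et3N, 4-(dimethylamino)pyridine) gives the diastereomeric bis-camphanates. The (2S,3S) bis-camphanate F7 is separated by crystallisation or chromatography and cleaved with K2CO3 in MeOH to the (2S,3S) alcohol F8, which enters step 8 in place of 13.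

**Step 3.** Most likely failure: slow vinyl transfer to a phenol shielded on both sides, with silyl migration to O4 and vinylation of the freed O3 as a competing path. Fallback: transfer vinylation from vinyl acetate with [Ir(cod)Cl]2 and Na2CO3 in toluene at 100 °C, a different mechanism (addition of the phenol to the coordinated vinyl ester and loss of acetate), setting out from 4 and returning at 6; no new compound is made.

**Step 2.** Most likely failure: incomplete regiocontrol, with silylation at O4 or at both oxygens. Fallback: exhaustive silylation followed by selective unmasking, setting out from 3 and returning at 4. Excess tert-butyldimethylsilyl chloride and imidazole give 3,4-bis(tert-butyldimethylsilyloxy)-5-methoxybenzonitrile F9. Its 4-O-silyl group, the more crowded one and the better leaving phenoxide (para to the nitrile), is then removed selectively with a limited amount of K2CO3 in MeOH at 0 °C to give 4.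

## Further compounds

F1 | step 5 | ethyl 2-[2-(tert-butyldimethylsilyloxy)-4-cyano-6-methoxyphenoxy]acetate | CCOC(=O)COc1c(OC)cc(C#N)cc1O[Si](C)(C)C(C)(C)C
F2 | step 5 | ethyl 2-[2-(tert-butyldimethylsilyloxy)-4-cyano-6-methoxyphenoxy]-3-[3,5-dimethoxy-4-(pivaloyloxy)phenyl]-3-hydroxypropanoate (racemic, both diastereomers) | CCOC(=O)C(Oc1c(OC)cc(C#N)cc1O[Si](C)(C)C(C)(C)C)C(O)c1cc(OC)c(OC(=O)C(C)(C)C)c(OC)c1
F3 | step 5 | 4-{2-[2-(tert-butyldimethylsilyloxy)-4-cyano-6-methoxyphenoxy]-1,3-dihydroxypropyl}-2,6-dimethoxyphenyl pivalate (racemic, both diastereomers) | OCC(Oc1c(OC)cc(C#N)cc1O[Si](C)(C)C(C)(C)C)C(O)c1cc(OC)c(OC(=O)C(C)(C)C)c(OC)c1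
F4 | step 5 | 4-{[1,3-dihydroxy-1-(4-hydroxy-3,5-dimethoxyphenyl)propan-2-yl]oxy}-3-hydroxy-5-methoxybenzonitrile (racemic, both diastereomers) | OCC(Oc1c(OC)cc(C#N)cc1O)C(O)c1cc(OC)c(O)c(OC)c1
F5 | step 6 | rac-4-[(3S)-3-(4-cyano-2-hydroxy-6-methoxyphenoxy)oxetan-2-yl]-2,6-dimethoxyphenyl pivalate (both C7 epimers) | N#Cc1cc(OC)c(O[C@H]2COC2c3cc(OC)c(OC(=O)C(C)(C)C)c(OC)c3)c(O)c1
F6 | step 6 | rac-4-[(3S)-7-cyano-3-(hydroxymethyl)-5-methoxy-2,3-dihydro-1,4-benzodioxin-2-yl]-2,6-dimethoxyphenyl pivalate (both C7 epimers) | COc1cc(C2Oc3cc(C#N)cc(OC)c3O[C@H]2CO)cc(OC)c1OC(=O)C(C)(C)C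
F7 | step 7 | bis-(1S,4R)-camphanate of the (2S,3S) enantiomer of 12 (acylated at the C9 oxygen and at the ring A phenol) | COc1cc([C@@H]2Oc3cc(C#N)cc(OC)c3O[C@H]2COC(=O)[C@]45OC(=O)[C@](C)(CC4)C5(C)C)cc(OC)c1OC(=O)[C@]67OC(=O)[C@](C)(CC6)C7(C)C
F8 | step 7 | (2S,3S)-3-(4-hydroxy-3,5-dimethoxyphenyl)-2-(hydroxymethyl)-8-methoxy-2,3-dihydro-1,4-benzodioxine-6-carbonitrile (single enantiomer of 12) | COc1cc([C@@H]2Oc3cc(C#N)cc(OC)c3O[C@H]2CO)cc(OC)c1O
F0 | step 3 | none | none
F9 | step 2 | 3,4-bis(tert-butyldimethylsilyloxy)-5-methoxybenzonitrile | COc1cc(C#N)cc(O[Si](C)(C)C(C)(C)C)c1O[Si](C)(C)C(C)(C)C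
A1 | alternative 1 | ethyl (2E)-3-[3-hydroxy-4-{[(2R)-1-hydroxy-3-(4-hydroxy-3,5-dimethoxyphenyl)propan-2-yl]oxy}-5-methoxyphenyl]prop-2-enoate | COc1cc(C[C@H](CO)Oc2c(O)cc(/C=C/C(=O)OCC)cc2OC)cc(OC)c1O
A2 | alternative 1 | ethyl (2E)-3-[(2S,3S)-3-(4-hydroxy-3,5-dimethoxyphenyl)-2-(hydroxymethyl)-8-methoxy-2,3-dihydro-1,4-benzodioxin-6-yl]prop-2-enoate | COc1cc([C@@H]2Oc3cc(/C=C/C(=O)OCC)cc(OC)c3O[C@H]2CO)cc(OC)c1O
A3 | alternative 2 | methyl 2-[3,5-dimethoxy-4-(triisopropylsilyloxy)phenyl]-7-methoxy-1,3-benzodioxole-5-carboxylate | COC(=O)c1cc(OC)c2OC(Oc2c1)c1cc(OC)c(O[Si](C(C)C)(C(C)C)C(C)C)c(OC)c1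
A4 | alternative 2 | ethyl diazoacetate | CCOC(=O)C=[N+]=[N-]
A5 | alternative 2 | 2-ethyl 6-methyl trans-3-[3,5-dimethoxy-4-(triisopropylsilyloxy)phenyl]-8-methoxy-2,3-dihydro-1,4-benzodioxine-2,6-dicarboxylate (C7 and C8 spatially as in 18) | COc1cc([C@@H]2Oc3cc(C(=O)OC)cc(OC)c3O[C@H]2C(=O)OCC)cc(OC)c1O[Si](C(C)C)(C(C)C)C(C)C
A6 | alternative 3 | bromo alcohol: 1-[4-(allyloxy)-3,5-dimethoxyphenyl]-2-{2-bromo-6-methoxy-4-[(1E)-3-(tert-butyldimethylsilyloxy)prop-1-en-1-yl]phenoxy}-3-(tert-butyldimethylsilyloxy)propan-1-ol (C7 and C8 spatially as in 18) | C=CCOc1c(OC)cc(cc1OC)[C@H](O)[C@H](CO[Si](C)(C)C(C)(C)C)Oc1c(Br)cc(/C=C/CO[Si](C)(C)C(C)(C)C)cc1OC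
A7 | alternative 3 | fully protected target (allyl on the ring A phenol, both primary alcohols as tert-butyldimethylsilyl ethers) | C=CCOc1c(OC)cc(cc1OC)[C@@H]1Oc2cc(/C=C/CO[Si](C)(C)C(C)(C)C)cc(OC)c2O[C@H]1CO[Si](C)(C)C(C)(C)C
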